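**Retrosynthetic overview**

1. Numbering and feature: unprimed is the 7-hydroxycoumarin half (benzene ring A, ether oxygen on C6) and primed is the 6',7'-dihydroxycoumarin half (benzene ring B, ether oxygen on C5'). Both pyranones are unsubstituted at C3/C4 and C3'/C4' and are fused at C4a and C4a', each of which is ortho to the lactone oxygen and para to a free phenol (C7–OH, C7'–OH).
2. Key disconnection: C4–C4a, O1–C2, C4'–C4a' and O1'–C2' are cut together, leading back to the unprotected pentaphenol diaryl ether and two ethyl propiolate units (twofold von Pechmann annulation). On ring B, C4a' lies between C8a'–OH and the C5' aryloxy group, so its preference over C8' (between C7'–OH and C8a'–OH) rests on the para C7'–OH alone.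
3. The pentaphenol comes from BBr3 cleavage of its trimethyl ether diphenol, which comes from a twofold Baeyer–Villiger oxidation and methanolysis of the diaryl ether dialdehyde.
4. The dialdehyde (C6–O–C5' ether bond) comes from an SNAr reaction of 3-hydroxy-4,5-dimethoxybenzaldehyde with 4-fluoro-3-methoxybenzaldehyde.
5. Ring order: benzene rings A and B are bought, the ether joins them first, and both pyranone rings are closed last in one operation.

Key step: step 4

Remark: neither formyl group of the diaryl ether has a free ortho or para hydroxyl, so the aldehyde-to-phenol change is planned as a peracid Baeyer–Villiger (Dakin-type) oxidation and not as the alkaline peroxide Dakin reaction.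

**Route**

Step 1
Reactants: 1 3-hydroxy-4,5-dimethoxybenzaldehyde; 2 4-fluoro-3-methoxybenzaldehyde
Product: 3 3-(4-formyl-2-methoxyphenoxy)-4,5-dimethoxybenzaldehyde
Conditions: K2CO3 (1.5 equiv), DMF, 110 °C
Reagents that add atoms: none
Why: Nucleophilic aromatic substitution (SNAr) in which the phenoxide of 1 adds to C4 of 2, activated by the para formyl group, and the Meisenheimer adduct loses fluoride; neither aldehyde is enolisable, so both should survive carbonate in hot DMF.

Step 2
Reactants: 3 3-(4-formyl-2-methoxyphenoxy)-4,5-dimethoxybenzaldehyde
Product: 5 3-(4-hydroxy-2-methoxyphenoxy)-4,5-dimethoxyphenol, via bis-formate 4 (not isolated)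
Conditions: mCPBA (2.4 equiv), CH2Cl2, 0 °C to rt; then K2CO3 (cat.), MeOH, rt
Reagents that add atoms: mCPBA, OOC(=O)c1cccc(Cl)c1
Why: Baeyer–Villiger (Dakin-type) oxidation in which both formyl groups sit on electron-rich rings (para aryloxy on ring A, 3,4,5-trioxygenation on ring B), so aryl migration in the Criegee adducts should outrun hydride migration and give the bis-formate, which mild methanolysis cleaves while the methyl and diaryl ethers stay intact.

Step 3
Reactants: 5 3-(4-hydroxy-2-methoxyphenoxy)-4,5-dimethoxyphenol
Product: 6 6-(2,4-dihydroxyphenoxy)benzene-1,2,4-triol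
Conditions: BBr3 (8 equiv), CH2Cl2, −78 °C to rt; then degassed H2O, 0 °C, Ar
Reagents that add atoms: none
Why: Lewis-acid ether cleavage in which BBr3 binds each methoxy oxygen and bromide attacks the methyl carbon (SN2), whereas the diaryl ether offers no sp3 carbon and should survive; the air-sensitive hydroxyquinol-type product is worked up with degassed solvents and used at once.

Step 4
Reactants: 6 6-(2,4-dihydroxyphenoxy)benzene-1,2,4-triol; 7 ethyl propiolate (3 equiv)
Product: 9 6,7-dihydroxy-5-[(7-hydroxy-2-oxo-2H-chromen-6-yl)oxy]-2H-chromen-2-one, via bis-hydroxycinnamate 8 (not isolated)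
Conditions: ZnCl2 (3 equiv), dioxane, 95 °C, Ar; then 1 M HCl
Reagents that add atoms: none
Why: Friedel–Crafts-type conjugate hydroarylation in which each ZnCl2-activated propiolate is attacked by the most nucleophilic open ring carbon, the one para to the future C7–OH on ring A and the one para to the future C7'–OH on ring B, which forms C4–C4a and C4'–C4a' and gives the bis-(Z)-2-hydroxycinnamate 8 (an E isomer would equilibrate under the hot acidic conditions). Each pyranone then closes by attack of the ortho hydroxyl (C8a–OH, C8a'–OH) on the cis ester with loss of ethanol, a 6-exo-trig acyl substitution that forms O1–C2 and O1'–C2'. The closest known reaction is the von Pechmann coumarin synthesis with propiolate, as in resorcinol to umbelliferone and hydroxyquinol to esculetin. No stereocentre is created, and the alkene geometry of 8 is fixed in the rings. The step needs site selectivity: on ring A the competing carbon C8 is the resorcinol 2-position between C7–OH and C8a–OH, the classically disfavoured site, whereas on ring B both open carbons are flanked by two oxygens (C4a' by C8a'–OH and the C5' aryloxy group, C8' by C7'–OH and C8a'–OH), so that there the choice rests on C4a' being para to the free C7'–OH, the strongest donor of the ring once the C6'/C7' catechol is chelated by ZnCl2, while C8' is para only to the diaryl ether oxygen, whose lone pair is shared with ring A. Because C4' stays unsubstituted there is no peri strain against the C5' aryloxy group, and because only C8a–OH and C8a'–OH are ortho to the new side chains the other three hydroxyls need no protection.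

**Compound list**

1 | 3-hydroxy-4,5-dimethoxybenzaldehyde | COc1cc(C=O)cc(O)c1OC | starting material
2 | 4-fluoro-3-methoxybenzaldehyde | COc1cc(C=O)ccc1F | starting material
3 | 3-(4-formyl-2-methoxyphenoxy)-4,5-dimethoxybenzaldehyde | COc1cc(C=O)ccc1Oc1cc(C=O)cc(OC)c1OC | intermediate
4 | 3-[4-(formyloxy)-2-methoxyphenoxy]-4,5-dimethoxyphenyl formate (bis-formate) | COc1cc(OC=O)ccc1Oc1cc(OC=O)cc(OC)c1OC | intermediate
5 | 3-(4-hydroxy-2-methoxyphenoxy)-4,5-dimethoxyphenol | COc1cc(O)ccc1Oc1cc(O)cc(OC)c1OC | intermediate
6 | 6-(2,4-dihydroxyphenoxy)benzene-1,2,4-triol | Oc1ccc(Oc2cc(O)cc(O)c2O)c(O)c1 | intermediate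
7 | ethyl propiolate | CCOC(=O)C#C | starting material
8 | ethyl (2Z)-3-{2-[5-((1Z)-3-ethoxy-3-oxoprop-1-en-1-yl)-2,4-dihydroxyphenoxy]-3,4,6-trihydroxyphenyl}prop-2-enoate (bis-hydroxycinnamate) | CCOC(=O)/C=C\c1cc(Oc2c(/C=C\C(=O)OCC)c(O)cc(O)c2O)c(O)cc1O | intermediate
9 | 6,7-dihydroxy-5-[(7-hydroxy-2-oxo-2H-chromen-6-yl)oxy]-2H-chromen-2-one | O=c1ccc2cc(Oc3c(O)c(O)cc4oc(=O)ccc34)c(O)cc2o1 | target

**Step count**

Total steps: 4. Longest linear sequence: 4 steps (from 1 or 2 to 9).

**Steps most likely to fail**

Step 4 (key step). The process at risk is carbon–carbon bond formation at C8' of ring B in competition with C4a', since both carbons lie between two oxygens and the preference for C4a' is an electronic expectation only. A second risk is oxidative or acid-induced degradation of the electron-rich pentaphenol before the second annulation is complete. The fallback sets out from 5 and annulates before deprotection by a different mechanism. Compound 5 and ethyl propiolate 7 with Pd(OAc)2 (cat.) in CF3CO2H/CH2Cl2 at rt should give 6,7-dimethoxy-5-[(7-methoxy-2-oxo-2H-chromen-6-yl)oxy]-2H-chromen-2-one F1. This is an electrophilic hydroarylation of the Fujiwara type by divalent palladium followed by lactonisation, known for 3,4-dimethoxyphenol and 3,4,5-trimethoxyphenol. In 5 the desired ring B carbon is para to a methoxy group and the competing one para to the aryloxy group, so the same site is expected. F1 is neutral and air-stable, so any ring B regioisomer could be removed on silica before deprotection. BBr3 in CH2Cl2 (−78 °C to rt) would then cleave the three methyl ethers and bring the route back at 9.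

Step 3. The process at risk is air oxidation of the hydroxyquinol ring to a hydroxyquinone during aqueous work-up and purification, together with retention of boron on the catechol unit. The fallback sets out from crude 6 and comes back at 6. The crude product would be acetylated at once (Ac2O, pyridine, rt) to the bench-stable 6-[2,4-bis(acetyloxy)phenoxy]benzene-1,2,4-triyl triacetate F2, which can be purified on silica and stored. Acid-catalysed methanolysis (HCl in degassed MeOH, rt, Ar) and evaporation would release 6 immediately before step 4.

Step 2. The process at risk is hydride instead of aryl migration in the Criegee adduct of the ring A aldehyde, which has only one para aryloxy donor; this would stop at the carboxylic acid. The fallback sets out from 1 and comes back at 5, with a methyl ketone as the phenol precursor on ring A. Compound 1 would be coupled under the conditions of step 1 with commercial 1-(4-fluoro-3-methoxyphenyl)ethanone (COc1cc(C(C)=O)ccc1F) to give 3-(4-acetyl-2-methoxyphenoxy)-4,5-dimethoxybenzaldehyde F3. mCPBA (CH2Cl2, cat. CF3CO2H, rt) should oxidise the ketone with aryl migration, methyl being a poor migrating group, and the ring B aldehyde as before, to give 3-[4-(acetyloxy)-2-methoxyphenoxy]-4,5-dimethoxyphenyl formate F4. Methanolysis (K2CO3 cat., MeOH, rt) would then return the route at 5.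

**Further compounds**

F1 | step 4 | 6,7-dimethoxy-5-[(7-methoxy-2-oxo-2H-chromen-6-yl)oxy]-2H-chromen-2-one | COc1cc2oc(=O)ccc2cc1Oc1c(OC)c(OC)cc2oc(=O)ccc12
F2 | step 3 | 6-[2,4-bis(acetyloxy)phenoxy]benzene-1,2,4-triyl triacetate | CC(=O)Oc1ccc(Oc2cc(OC(C)=O)cc(OC(C)=O)c2OC(C)=O)c(OC(C)=O)c1
F3 | step 2 | 3-(4-acetyl-2-methoxyphenoxy)-4,5-dimethoxybenzaldehyde | COc1cc(C(C)=O)ccc1Oc1cc(C=O)cc(OC)c1OC
F4 | step 2 | 3-[4-(acetyloxy)-2-methoxyphenoxy]-4,5-dimethoxyphenyl formate | COc1cc(OC(C)=O)ccc1Oc1cc(OC=O)cc(OC)c1OC
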